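**Retrosynthetic overview**

1. The target is read as (−)-fisetinidol-(4α→6)-(−)-fisetinidol-(4α→6)-(+)-catechin carrying a third (−)-fisetinidol 4α→8 on the catechin; every flavan unit is 2R,3S and every interflavan bond is 3,4-trans.
2. Last disconnection: the catechin C6–C4 bond, made from the C4 cation (A-ring quinone methide) of a [4,6]-bifisetinidol 4-ol and the [4,8]-fisetinidol–catechin dimer.
3. Both dimers come from one electrophile, mollisacacidin (the flavan-3,4-diol), made once by borohydride reduction of (2R,3R)-fustin; catechin is bought.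
4. The only ring that is built is the pyranone ring of fustin: one-flask oxa-Michael closure of a 2'-hydroxychalcone plus C3 hydroxylation of the flavanone enolate under a chiral ammonium catalyst, setting C2 and C3 together.
5. Ring order: chalcone (aldol), then the fisetinidol C-ring (made once, used three times), then the C4–C8, C4–C6 and C4–C6 interflavan bonds; no ring is formed afterwards.

Assumption: 4'-benzyloxy-2'-hydroxyacetophenone and 3,4-bis(benzyloxy)benzaldehyde are taken as inexpensive catalogue compounds (each is otherwise one benzylation away from resacetophenone or protocatechualdehyde).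

**Step 1**
Reactants: 1 4'-benzyloxy-2'-hydroxyacetophenone; 2 3,4-bis(benzyloxy)benzaldehyde
Product: 3 (E)-2'-hydroxy-3,4,4'-tris(benzyloxy)chalcone (tri-O-benzylbutein)
Conditions: KOH (5 equiv), EtOH–H2O, rt, 48 h; then 1 M HCl
Reagents that add atoms: none
Why: Claisen–Schmidt aldol condensation, in which the acetophenone enolate adds to the non-enolisable aldehyde and E1cB dehydration gives the conjugated (E)-enone, the hydrogen-bonded 2'-OH staying free as the later ring-closing nucleophile.

**Step 2**
Reactants: 3 tri-O-benzylbutein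
Product: 5 (2R,3R)-7,3',4'-tri-O-benzylfustin, via tri-O-benzylbutin 4 (not isolated)
Conditions: N-(9-anthracenylmethyl)cinchonidinium chloride (10 mol %), Cs2CO3 (20 mol %), 30% aq H2O2 (1.5 equiv), toluene, −10 °C
Reagents that add atoms: hydrogen peroxide, OO
Why: Proposed new method: the ammonium-paired 2'-phenoxide closes the pyranone ring by reversible 6-endo oxa-Michael addition (chalcone-isomerase logic) to give flavanone 4, whose C3 enolate is hydroxylated by H2O2 anti to the 2-aryl group (flavanone-3-hydroxylase logic), so the 2,3-trans relationship is substrate-controlled and also thermodynamically preferred, while the absolute configuration is selected by the chiral cation discriminating the two enantiomeric enolate ion pairs, which interconvert rapidly through retro-oxa-Michael opening, in the hydroxylation step (dynamic kinetic resolution); the closest known chemistry is the Algar–Flynn–Oyamada reaction, which gives racemic trans-dihydroflavonols from 6'-unsubstituted 2'-hydroxychalcones at low temperature, combined with cinchona phase-transfer asymmetric epoxidation of chalcones with H2O2 and phase-transfer α-hydroxylation of ketone enolates.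

**Step 3**
Reactants: 5 (2R,3R)-7,3',4'-tri-O-benzylfustin
Product: 6 (2R,3R)-fustin
Conditions: H2 (1 atm), 10% Pd/C, THF–MeOH, rt; recrystallise
Reagents that add atoms: none
Why: Catalytic hydrogenolysis of the three aryl benzyl ethers, in which the vinylogous-ester-type aryl ketone and both stereocentres are untouched at 1 atm under neutral conditions, and recrystallisation raises the ee.

**Step 4**
Reactants: 6 (2R,3R)-fustin
Product: 7 (+)-mollisacacidin, (2R,3S,4R)-2,3-trans-3,4-trans-flavan-3,4-diol
Conditions: NaBH4 (4 equiv), EtOH, 0 °C to rt, N2; AcOH to pH 5–6, EtOAc extraction; crystallise from water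
Reagents that add atoms: none
Why: Borohydride reduction of the C4 aryl ketone of a 2,3-trans-dihydroflavonol, in which hydride is delivered to the face syn to the 3-OH so that the new 4-OH is trans to it (4R, 4α), and the mild acetic acid quench avoids ionising the acid-labile benzylic 4-OH.

**Step 5**
Reactants: 7 (+)-mollisacacidin; 8 (+)-catechin (4 equiv)
Product: 9 fisetinidol-(4α→8)-catechin
Conditions: 0.1 M aq HCl, rt, N2, 5 h; EtOAc extraction; Sephadex LH-20 (EtOH)
Reagents that add atoms: none
Why: In dilute acid 7 ionises to the 7-OH-stabilised C4 benzylic cation (A-ring quinone methide) and undergoes biomimetic SN1 Friedel–Crafts alkylation of the phloroglucinol ring of excess catechin, mainly at the more accessible C8 and mainly anti to the 3-OH, to set the new C4 as 4α (4S), the 4β and C6 isomers being removed by chromatography.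

**Step 6**
Reactants: 7 (+)-mollisacacidin (2 equiv)
Product: 10 fisetinidol-(4α→6)-mollisacacidin
Conditions: 0.1 M aq HCl (0.2 M in 7), rt, N2, stopped by EtOAc extraction at about 35% conversion (HPLC); Sephadex LH-20; recovered 7 recycled
Reagents that add atoms: none
Why: The same acid-induced flavan-4-yl cation is captured by the resorcinol-type A-ring of a second molecule of 7 at C6 (para to O1, ortho to 7-OH, less hindered than C8) anti to the 3-OH to give the 4α (4R) bond, and stopping at low conversion keeps this step-growth Friedel–Crafts self-condensation at the dimer, whose own 4-OH configuration is irrelevant because it is ionised in the next step.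

**Step 7**
Reactants: 9 fisetinidol-(4α→8)-catechin (2.5 equiv); 10 fisetinidol-(4α→6)-mollisacacidin
Product: 11 fisetinidol-(4α→6)-fisetinidol-(4α→6)-[fisetinidol-(4α→8)]-catechin (target)
Conditions: 0.1 M aq HCl–EtOH (9:1), rt, N2, 24 h; Sephadex LH-20, then RP-HPLC
Reagents that add atoms: none
Why: Biomimetic SN1 Friedel–Crafts coupling in which the C4 cation of 10 is trapped by catechin C6 of 9, the only phloroglucinol-type carbon left and far more nucleophilic than any resorcinol-type ring present, with attack anti to the 3-OH of the 2,3-trans unit setting the last stereocentre as 4α (4S), while the existing 5-deoxy interflavan bonds and C2/C3 centres are stable to 0.1 M HCl at rt.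

**Compound list**

1 | 4'-benzyloxy-2'-hydroxyacetophenone, 1-[4-(benzyloxy)-2-hydroxyphenyl]ethan-1-one | CC(=O)c1ccc(OCc2ccccc2)cc1O | starting material
2 | 3,4-bis(benzyloxy)benzaldehyde | O=Cc1ccc(OCc2ccccc2)c(OCc2ccccc2)c1 | starting material
3 | tri-O-benzylbutein, (E)-1-[4-(benzyloxy)-2-hydroxyphenyl]-3-[3,4-bis(benzyloxy)phenyl]prop-2-en-1-one | O=C(/C=C/c1ccc(OCc2ccccc2)c(OCc2ccccc2)c1)c1ccc(OCc2ccccc2)cc1O | intermediate
4 | tri-O-benzylbutin, (2S)-7-(benzyloxy)-2-[3,4-bis(benzyloxy)phenyl]chroman-4-one; formed by the oxa-Michael closure and consumed through its C3 enolate, drawn as the neutral flavanone | O=C1C[C@@H](c2ccc(OCc3ccccc3)c(OCc3ccccc3)c2)Oc2cc(OCc3ccccc3)ccc21 | intermediate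
5 | (2R,3R)-7-(benzyloxy)-2-[3,4-bis(benzyloxy)phenyl]-3-hydroxychroman-4-one (2,3-trans; tri-O-benzylfustin) | O=C1c2ccc(OCc3ccccc3)cc2O[C@H](c2ccc(OCc3ccccc3)c(OCc3ccccc3)c2)[C@H]1O | intermediate
6 | (2R,3R)-fustin, (2R,3R)-2-(3,4-dihydroxyphenyl)-3,7-dihydroxychroman-4-one | O=C1c2ccc(O)cc2O[C@H](c2ccc(O)c(O)c2)[C@H]1O | intermediate
7 | (+)-mollisacacidin, (2R,3S,4R)-2-(3,4-dihydroxyphenyl)chromane-3,4,7-triol (2,3-trans-3,4-trans) | Oc1ccc2c(c1)O[C@H](c1ccc(O)c(O)c1)[C@@H](O)[C@@H]2O | intermediate
8 | (+)-catechin, (2R,3S)-2-(3,4-dihydroxyphenyl)chromane-3,5,7-triol | Oc1cc(O)c2c(c1)O[C@H](c1ccc(O)c(O)c1)[C@@H](O)C2 | starting material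
9 | fisetinidol-(4α→8)-catechin: (2R,3S)-catechin bearing at C8 the (2R,3S,4S)-2-(3,4-dihydroxyphenyl)-3,7-dihydroxychroman-4-yl group (3,4-trans) | c1c(O)c2c(c([C@@H]3c4ccc(O)cc4O[C@H](c4ccc(O)c(O)c4)[C@H]3O)c1O)O[C@H](c1ccc(O)c(O)c1)[C@@H](O)C2 | intermediate
10 | fisetinidol-(4α→6)-mollisacacidin: (2R,3S,4R)-mollisacacidin bearing at C6 the (2R,3S,4R)-2-(3,4-dihydroxyphenyl)-3,7-dihydroxychroman-4-yl group (3,4-trans) | Oc1ccc2c(c1)O[C@H](c1ccc(O)c(O)c1)[C@@H](O)[C@@H]2c1cc2c(cc1O)O[C@H](c1ccc(O)c(O)c1)[C@@H](O)[C@@H]2O | intermediate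
11 | fisetinidol-(4α→6)-fisetinidol-(4α→6)-[fisetinidol-(4α→8)]-catechin; terminal unit 2R,3S,4R, middle unit 2R,3S,4S, catechin 2R,3S, C8-linked unit 2R,3S,4S | Oc1ccc2c(c1)O[C@H](c1ccc(O)c(O)c1)[C@@H](O)[C@@H]2c1cc2c(cc1O)O[C@H](c1ccc(O)c(O)c1)[C@@H](O)[C@@H]2c1c(O)c2c(c([C@@H]3c4ccc(O)cc4O[C@H](c4ccc(O)c(O)c4)[C@H]3O)c1O)O[C@H](c1ccc(O)c(O)c1)[C@@H](O)C2 | target

**Step count and risks**

Total steps: 7. Longest linear sequence: 6 (steps 1, 2, 3, 4, then 5 or 6, then 7).

The three steps most likely to fail are steps 2, 6 and 7.

Step 2 is the highest risk. The asymmetric induction is unprecedented, the sense of induction with the cinchonidinium salt must be checked on first run (the cinchoninium pseudo-enantiomer is the obvious switch), and over-oxidation to the flavonol or a competing Weitz–Scheffer epoxide pathway could erode yield or ee. The fallback sets out from 3 and returns at 5 by an epoxide-based ring closure. Chalcone 3 is protected (MOMCl, NaH, THF, 0 °C) as the 2'-O-methoxymethyl chalcone F1. Juliá–Colonna epoxidation (poly-L-leucine, urea–H2O2, DBU, THF, rt) then gives the (αR,βS)-epoxychalcone F2. Warming F2 in HCl/MeOH (50 °C) removes the MOM group, and the freed phenol opens the epoxide at the benzylic carbon (6-endo) with inversion. C3 keeps the configuration of the epoxide α-carbon and C2 settles trans, giving 5.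

Step 6 is risky because 7 is both nucleophile and electrophile, so dimer 10 forms alongside recovered monomer, higher oligomers and the 4β epimer. The fallback sets out from 7 and returns at 11, replacing the 4-OH of the lower unit by a latent leaving group. Part of 7 is converted with benzyl mercaptan in acetic acid into 4α-benzylsulfanylfisetinidol F3 (either C4 epimer serves). F3 (3 equiv) is alkylated at C6 by the cation from the remaining 7 in 0.1 M HCl at rt, giving fisetinidol-(4α→6)-(4α-benzylsulfanyl)fisetinidol F4. Its thioether ionises far more slowly than a 4-OH, so growth stops at the dimer. F4 is then activated with AgBF4 (THF, 0 °C) in the presence of 9 to form the catechin C6–C4 bond and give 11 directly.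

Step 7 is risky because catechin C6 in 9 is flanked by two hydroxyls and sits next to the C8 flavanyl group, the electrophile is a bulky dimer that can also self-condense, and the 4α/4β ratio may be modest. The fallback sets out from 9 and returns at 11 by linear chain growth with the small monomeric electrophile. Compound 9 is condensed with 7 (0.1 M HCl, rt) to give the angular trimer fisetinidol-(4α→8)-catechin-(6→4α)-fisetinidol F5. A second condensation of F5 with 7 under the same conditions then adds the last unit at C6 of the fisetinidol on catechin C6 to give 11. The regioisomer on the other fisetinidol unit and the 4β epimers are separated by RP-HPLC.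

**Further compounds**

F1 | step 2 | (E)-1-[4-(benzyloxy)-2-(methoxymethoxy)phenyl]-3-[3,4-bis(benzyloxy)phenyl]prop-2-en-1-one | COCOc1cc(OCc2ccccc2)ccc1C(=O)/C=C/c1ccc(OCc2ccccc2)c(OCc2ccccc2)c1
F2 | step 2 | [4-(benzyloxy)-2-(methoxymethoxy)phenyl][(2R,3S)-3-[3,4-bis(benzyloxy)phenyl]oxiran-2-yl]methanone (trans, αR,βS) | COCOc1cc(OCc2ccccc2)ccc1C(=O)[C@@H]3O[C@H]3c4ccc(OCc5ccccc5)c(OCc5ccccc5)c4
F3 | step 6 | 4α-benzylsulfanylfisetinidol, (2R,3R,4R)-4-(benzylsulfanyl)-2-(3,4-dihydroxyphenyl)chromane-3,7-diol (2,3-trans-3,4-trans; the C3 descriptor changes only because sulfur raises the CIP rank of C4) | Oc1ccc2c(c1)O[C@H](c1ccc(O)c(O)c1)[C@@H](O)[C@@H]2SCc1ccccc1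
F4 | step 6 | fisetinidol-(4α→6)-(4α-benzylsulfanyl)fisetinidol, all 2,3-trans-3,4-trans | Oc1ccc2c(c1)O[C@H](c1ccc(O)c(O)c1)[C@@H](O)[C@@H]2c1cc2c(cc1O)O[C@H](c1ccc(O)c(O)c1)[C@@H](O)[C@@H]2SCc1ccccc1
F5 | step 7 | fisetinidol-(4α→8)-catechin-(6→4α)-fisetinidol (angular trimer, all 2,3-trans-3,4-trans) | c1cc2c(cc1O)O[C@H](c1ccc(O)c(O)c1)[C@@H](O)[C@@H]2c1c(O)c2c(c([C@@H]3c4ccc(O)cc4O[C@H](c4ccc(O)c(O)c4)[C@H]3O)c1O)O[C@H](c1ccc(O)c(O)c1)[C@@H](O)C2
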